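**Retrosynthetic overview**

1. Target 21 ⇐ TIPS ether 20 ⇐ alcohol 19: the endgame is acetylation of the C7 hydroxyl and desilylation of the phenol.
2. Key disconnection C7–C8: 19 ⇐ secondary boronic ester 13 (C8–B) + lithiated veratryl carbamate 16 (C7 carbenoid). A 1,2-shift of C8 from boron to C7 forms the bond; oxidation of the new C7–B bond gives the C7 oxygen.
3. 13 ⇐ benzylboronate 6 by two sparteine-controlled one-carbon homologations with lithiated ethyl carbamate (C8' with (–)-sparteine, C8 with (+)-sparteine); 6 ⇐ aryl bromide 2 + bromomethylboronate 3. Every C–C bond of the chain and all three stereocentres thus come from one reaction type.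
4. Enabling feature: C7 is a benzylic CH–O carbon on the 3,4-dimethoxyphenyl ring. As an O-carbamate it can be lithiated at C7, its C7–O bond is the leaving group for the shift of C8 from boron, and the C7–B bond left behind is oxidised back to C7–O.
5. Rings: none is formed. Both benzene rings are bought and the chain C7'–C8'–C8–C7 is grown on boron one carbon at a time.

Key step: step 6

Assumption: the sense of induction of the bis(oxazoline) ligand in step 6 is assigned by analogy; if the (S,S)-ligand should favour the (S)-epimer of 16, its antipode is used and nothing else changes (ethyl N,N-diisopropylcarbamate and both sparteine antipodes are taken as purchased).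

Abbreviations: TIPS = tri(propan-2-yl)silyl; Bpin = 4,4,5,5-tetramethyl-1,3,2-dioxaborolan-2-yl; Cb = N,N-di(propan-2-yl)carbamoyl; Ar = 3-methoxy-4-(TIPS-oxy)phenyl; Ar' = 3,4-dimethoxyphenyl. Chain atoms are called C7 (carbinol carbon), C8, C8' and C7' (benzylic CH2).

**Route**

Step 1
Reactants: 1 4-bromo-2-methoxyphenol
Product: 2 (4-bromo-2-methoxyphenoxy)tri(propan-2-yl)silane
Conditions: TIPSCl, imidazole, DMF, rt
Reagents that add atoms: chlorotri(propan-2-yl)silane (TIPSCl), CC(C)[Si](Cl)(C(C)C)C(C)C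
Why: Imidazole-promoted O-silylation of the phenol (silyl ether formation) masks the only acidic proton as a TIPS ether that should survive the organolithium steps and mild base and is removed by fluoride at the end.

Step 2
Reactants: 2 (4-bromo-2-methoxyphenoxy)tri(propan-2-yl)silane; 3 2-(bromomethyl)-4,4,5,5-tetramethyl-1,3,2-dioxaborolane
Product: 6 2-{[3-methoxy-4-(TIPS-oxy)phenyl]methyl}-4,4,5,5-tetramethyl-1,3,2-dioxaborolane (ArCH2Bpin), via aryl Grignard reagent 4 (not isolated), via bromomethyl boronate complex 5 (not isolated)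
Conditions: Mg, I2 (cat.), THF, 45 °C; then 3, –78 °C to rt
Reagents that add atoms: none
Why: Magnesium insertion gives the aryl Grignard reagent, which adds to boron of 3 and then shifts from boron to carbon with loss of bromide (Matteson-type 1,2-metallate homologation), a standard way from aryl metals to benzylboronic esters.

Step 3
Reactants: 6 ArCH2Bpin; 7 ethyl N,N-di(propan-2-yl)carbamate
Product: 10 2-{(2R)-1-[3-methoxy-4-(TIPS-oxy)phenyl]propan-2-yl}-4,4,5,5-tetramethyl-1,3,2-dioxaborolane, via (S)-lithiated ethyl carbamate 8 (not isolated), via boronate complex 9 (not isolated)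
Conditions: 7, s-BuLi, (–)-sparteine, Et2O, –78 °C, 5 h; then 6, –78 °C; then MgBr2·OEt2, –78 °C to reflux
Reagents that add atoms: none
Why: Lithiation–borylation (1,2-metallate rearrangement of a boronate complex): (–)-sparteine-directed removal of the pro-S proton of 7 gives the configurationally stable (S)-carbenoid 8, which is borylated with retention and then receives the benzyl group from boron anti to the leaving carbamate with inversion, so that C8' should be set as R under reagent control.

Step 4
Reactants: 10 (R)-boronic ester from step 3; 7 ethyl N,N-di(propan-2-yl)carbamate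
Product: 13 2-{(2S,3R)-4-[3-methoxy-4-(TIPS-oxy)phenyl]-3-methylbutan-2-yl}-4,4,5,5-tetramethyl-1,3,2-dioxaborolane, via (R)-lithiated ethyl carbamate 11 (not isolated), via boronate complex 12 (not isolated)
Conditions: 7, s-BuLi, (+)-sparteine, Et2O, –78 °C, 5 h; then 10, –78 °C; then MgBr2·OEt2, –78 °C to reflux
Reagents that add atoms: none
Why: The same lithiation–borylation with the mirror-image carbenoid 11 from (+)-sparteine: the secondary alkyl group of 10 migrates with retention at C8' and the new carbon C8 should be set as S under reagent control, which gives the (8S,8'R) dimethyl pair of the target.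

Step 5
Reactants: 14 (3,4-dimethoxyphenyl)methanol
Product: 15 (3,4-dimethoxyphenyl)methyl N,N-di(propan-2-yl)carbamate
Conditions: CbCl, Et3N, CH2Cl2, reflux
Reagents that add atoms: N,N-di(propan-2-yl)carbamoyl chloride (CbCl), CC(C)N(C(C)C)C(Cl)=O
Why: Carbamoylation of the primary benzylic alcohol (acyl substitution at the carbamoyl chloride) installs the group that directs benzylic lithiation and later leaves from C7.

Step 6
Reactants: 15 (3,4-dimethoxyphenyl)methyl N,N-di(propan-2-yl)carbamate; 13 (2S,3R)-boronic ester from step 4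
Product: 19 (1R,2S,3R)-1-(3,4-dimethoxyphenyl)-4-[3-methoxy-4-(TIPS-oxy)phenyl]-2,3-dimethylbutan-1-ol, via (R)-lithiated benzylic carbamate 16 (not isolated), via boronate complex 17 (not isolated), via benzylic boronic ester 18 (not isolated)
Conditions: 15, s-BuLi, (S,S)-iPr-BOX [2,2-bis((4S)-4-isopropyl-4,5-dihydrooxazol-2-yl)propane], toluene, –78 °C, 2 h; then 13, –78 °C, 2 h; MgBr2·OEt2, MeOH, –78 °C to rt; then NaBO3·4H2O, THF/H2O, rt
Reagents that add atoms: sodium perborate tetrahydrate (peroxoborate salt; one oxygen ends on C7), [Na+].[Na+].O[B-]1(O)OO[B-](O)(O)OO1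
Why: Proposed new method: s-BuLi removes a benzylic proton of 15 under direction by the carbamate carbonyl; the resulting α-lithio carbamate 16 is configurationally labile and, as its bis(oxazoline) complex, is expected to settle by thermodynamic resolution on the (R)-epimer, which adds to boron of 13 with retention to give boronate complex 17. On warming with MgBr2·OEt2/MeOH the C8–B bond should shift to C7 anti-periplanar to the departing carbamate (inversion at C7, retention at C8), which forms the C7–C8 bond, and perborate then replaces boron by oxygen with retention, so that C7 is R in 19. The closest known reaction types are the lithiation–borylation homologation of secondary boronic esters with configurationally stable lithiated carbamates and the ligand-mediated dynamic resolution of lithiated primary benzyl carbamates before electrophilic trapping; their combination on a labile primary benzylic carbenoid is what is new. No ring is closed. C7 is the only new stereocentre and is set by the ligand, while C8 and C8' are carried through unchanged because a migrating sp3 carbon keeps its configuration. The step needs benzylic rather than ring lithiation (secured by the proximity effect of the carbamate), migration of C8 alone (the pinacol oxygens do not migrate) and no return of 17 to its components (suppressed by MgBr2/MeOH).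

Step 7
Reactants: 19 (1R,2S,3R)-alcohol from step 6
Product: 20 (1R,2S,3R)-1-(3,4-dimethoxyphenyl)-4-[3-methoxy-4-(TIPS-oxy)phenyl]-2,3-dimethylbutyl acetate
Conditions: Ac2O, pyridine, DMAP (cat.), CH2Cl2, 0 °C to rt
Reagents that add atoms: acetic anhydride, CC(=O)OC(C)=O
Why: DMAP-catalysed acylation of the only free hydroxyl group; the reaction is at oxygen, so C7 keeps its configuration.

Step 8
Reactants: 20 TIPS-protected acetate from step 7
Product: 21 (1R,2S,3R)-1-(3,4-dimethoxyphenyl)-4-(4-hydroxy-3-methoxyphenyl)-2,3-dimethylbutyl acetate (target)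
Conditions: TBAF, AcOH, THF, 0 °C
Reagents that add atoms: none
Why: Fluoride cleaves the aryl silyl ether (desilylation), and buffering with acetic acid keeps the liberated phenol protonated so that the C7 acetate should be neither transferred nor hydrolysed.

**Compound list**

1 | 4-bromo-2-methoxyphenol | COc1cc(Br)ccc1O | starting material
2 | (4-bromo-2-methoxyphenoxy)tri(propan-2-yl)silane | COc1cc(Br)ccc1O[Si](C(C)C)(C(C)C)C(C)C | intermediate
3 | 2-(bromomethyl)-4,4,5,5-tetramethyl-1,3,2-dioxaborolane | BrCB1OC(C)(C)C(C)(C)O1 | starting material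
4 | [3-methoxy-4-(TIPS-oxy)phenyl]magnesium bromide | COc1cc([Mg]Br)ccc1O[Si](C(C)C)(C(C)C)C(C)C | intermediate (not isolated)
5 | bromomagnesium (bromomethyl)[3-methoxy-4-(TIPS-oxy)phenyl](pinacolato)borate | Br[Mg+].COc1cc(ccc1O[Si](C(C)C)(C(C)C)C(C)C)[B-]2(CBr)OC(C)(C)C(C)(C)O2 | intermediate (not isolated)
6 | 2-{[3-methoxy-4-(TIPS-oxy)phenyl]methyl}-4,4,5,5-tetramethyl-1,3,2-dioxaborolane | COc1cc(CB2OC(C)(C)C(C)(C)O2)ccc1O[Si](C(C)C)(C(C)C)C(C)C | intermediate
7 | ethyl N,N-di(propan-2-yl)carbamate | CCOC(=O)N(C(C)C)C(C)C | starting material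
8 | (1S)-1-lithioethyl N,N-di(propan-2-yl)carbamate ((–)-sparteine complex) | C[C@@H](OC(=O)N(C(C)C)C(C)C)[Li] | intermediate (not isolated)
9 | lithium [(1S)-1-(Cb-oxy)ethyl]{[3-methoxy-4-(TIPS-oxy)phenyl]methyl}(pinacolato)borate | [Li+].C[C@@H](OC(=O)N(C(C)C)C(C)C)[B-]1(Cc2ccc(O[Si](C(C)C)(C(C)C)C(C)C)c(OC)c2)OC(C)(C)C(C)(C)O1 | intermediate (not isolated)
10 | 2-{(2R)-1-[3-methoxy-4-(TIPS-oxy)phenyl]propan-2-yl}-4,4,5,5-tetramethyl-1,3,2-dioxaborolane | COc1cc(C[C@@H](C)B2OC(C)(C)C(C)(C)O2)ccc1O[Si](C(C)C)(C(C)C)C(C)C | intermediate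
11 | (1R)-1-lithioethyl N,N-di(propan-2-yl)carbamate ((+)-sparteine complex) | C[C@H](OC(=O)N(C(C)C)C(C)C)[Li] | intermediate (not isolated)
12 | lithium [(1R)-1-(Cb-oxy)ethyl]{(2R)-1-[3-methoxy-4-(TIPS-oxy)phenyl]propan-2-yl}(pinacolato)borate | [Li+].C[C@H](OC(=O)N(C(C)C)C(C)C)[B-]1([C@H](C)Cc2ccc(O[Si](C(C)C)(C(C)C)C(C)C)c(OC)c2)OC(C)(C)C(C)(C)O1 | intermediate (not isolated)
13 | 2-{(2S,3R)-4-[3-methoxy-4-(TIPS-oxy)phenyl]-3-methylbutan-2-yl}-4,4,5,5-tetramethyl-1,3,2-dioxaborolane | COc1cc(C[C@@H](C)[C@H](C)B2OC(C)(C)C(C)(C)O2)ccc1O[Si](C(C)C)(C(C)C)C(C)C | intermediate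
14 | (3,4-dimethoxyphenyl)methanol | COc1ccc(CO)cc1OC | starting material
15 | (3,4-dimethoxyphenyl)methyl N,N-di(propan-2-yl)carbamate | COc1ccc(COC(=O)N(C(C)C)C(C)C)cc1OC | intermediate
16 | (R)-(3,4-dimethoxyphenyl)(lithio)methyl N,N-di(propan-2-yl)carbamate (bis(oxazoline) complex) | COc1ccc(cc1OC)[C@H](OC(=O)N(C(C)C)C(C)C)[Li] | intermediate (not isolated)
17 | lithium [(R)-(Cb-oxy)(3,4-dimethoxyphenyl)methyl]{(2S,3R)-4-[3-methoxy-4-(TIPS-oxy)phenyl]-3-methylbutan-2-yl}(pinacolato)borate | [Li+].COc1ccc(cc1OC)[C@H](OC(=O)N(C(C)C)C(C)C)[B-]2(OC(C)(C)C(C)(C)O2)[C@@H](C)[C@H](C)Cc3ccc(O[Si](C(C)C)(C(C)C)C(C)C)c(OC)c3 | intermediate (not isolated)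
18 | 2-{(1R,2R,3R)-1-(3,4-dimethoxyphenyl)-4-[3-methoxy-4-(TIPS-oxy)phenyl]-2,3-dimethylbutyl}-4,4,5,5-tetramethyl-1,3,2-dioxaborolane (same spatial arrangement as 19; the descriptor at C2 changes because boron lowers the rank of C1) | COc1ccc(cc1OC)[C@H](B2OC(C)(C)C(C)(C)O2)[C@@H](C)[C@H](C)Cc3ccc(O[Si](C(C)C)(C(C)C)C(C)C)c(OC)c3 | intermediate (not isolated)
19 | (1R,2S,3R)-1-(3,4-dimethoxyphenyl)-4-[3-methoxy-4-(TIPS-oxy)phenyl]-2,3-dimethylbutan-1-ol | COc1cc(C[C@@H](C)[C@H](C)[C@@H](O)c2ccc(OC)c(OC)c2)ccc1O[Si](C(C)C)(C(C)C)C(C)C | intermediate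
20 | (1R,2S,3R)-1-(3,4-dimethoxyphenyl)-4-[3-methoxy-4-(TIPS-oxy)phenyl]-2,3-dimethylbutyl acetate | COc1cc(C[C@@H](C)[C@H](C)[C@@H](OC(C)=O)c2ccc(OC)c(OC)c2)ccc1O[Si](C(C)C)(C(C)C)C(C)C | intermediate
21 | (1R,2S,3R)-1-(3,4-dimethoxyphenyl)-4-(4-hydroxy-3-methoxyphenyl)-2,3-dimethylbutyl acetate | COc1cc(C[C@@H](C)[C@H](C)[C@@H](OC(C)=O)c2ccc(OC)c(OC)c2)ccc1O | target

**Summary**

Total step count: 8. Longest linear sequence: 7 steps (steps 1, 2, 3, 4, 6, 7, 8); step 5 is a one-step side branch.

**Three steps most likely to fail**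

1. Step 6 (proposed new method). The lithiated carbamate 16 may epimerise at C7 faster than it is captured by 13, or the ligand may not differentiate the two epimeric lithium complexes enough, so that C7 is formed without control. Complex 17 may also fall back to its components before the 1,2-shift. The fallback uses known lithiation–borylation with a configurationally stable primary alkyl carbenoid and lets the aryl group migrate. It sets out from 13. Insertion of chloromethyllithium (BrCH2Cl, n-BuLi, THF, –78 °C to rt; Matteson homologation) should give the one-carbon-extended primary boronic ester F1. Perborate oxidation should give the primary alcohol F2, and carbamoylation (CbCl, Et3N) the primary carbamate F3. s-BuLi/(–)-sparteine should then remove the pro-S proton at C7 to give the configurationally stable lithiated carbamate F4, which is borylated with purchased 2-(3,4-dimethoxyphenyl)-4,4,5,5-tetramethyl-1,3,2-dioxaborolane to the aryl boronate complex F5. The 1,2-shift of the aryl group with inversion should give 18, where the fallback comes back to the route; 18 is oxidised to 19 as in step 6. In this variant the C7–C8 bond comes from the methylene insertion and C7 is set by sparteine.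

2. Step 4. Complex formation between the hindered secondary boronic ester 10 and carbenoid 11 may be slow or reversible and the 1,2-shift incomplete, so that 10 is recovered or the pairing at C8/C8' erodes. The fallback exchanges the roles at C8, so that the boron partner is small and unhindered. It sets out from 10. Chloromethyllithium should give the methylene-extended boronic ester F6, perborate oxidation the primary alcohol F7, and carbamoylation the carbamate F8. s-BuLi/(–)-sparteine should give the (S)-lithiated carbamate F9, which adds to purchased methylboronic acid pinacol ester to give the methyl boronate complex F10. Shift of the methyl group (MgBr2·OEt2, reflux) with inversion should then give 13, where the fallback comes back to the route.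

3. Step 8. During desilylation the acetyl group may move from the C7 oxygen to the phenoxide, or the electron-rich benzylic acetate may be lost by solvolysis. The fallback changes the order of the protecting-group operations and sets out from 19. TBAF should give the free phenol–alcohol F11, and Ac2O/pyridine the diacetate F12. The aryl acetate, which is by far the better acyl donor, is then cleaved selectively (NH4OAc, aqueous MeOH, rt) to give 21, where the fallback comes back to the route.

**Further compounds**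

F1 | step 6 | 2-{(2R,3R)-4-[3-methoxy-4-(TIPS-oxy)phenyl]-2,3-dimethylbutyl}-4,4,5,5-tetramethyl-1,3,2-dioxaborolane | COc1cc(C[C@@H](C)[C@H](C)CB2OC(C)(C)C(C)(C)O2)ccc1O[Si](C(C)C)(C(C)C)C(C)C
F2 | step 6 | (2S,3R)-4-[3-methoxy-4-(TIPS-oxy)phenyl]-2,3-dimethylbutan-1-ol | COc1cc(C[C@@H](C)[C@H](C)CO)ccc1O[Si](C(C)C)(C(C)C)C(C)C
F3 | step 6 | (2S,3R)-4-[3-methoxy-4-(TIPS-oxy)phenyl]-2,3-dimethylbutyl N,N-di(propan-2-yl)carbamate | COc1cc(C[C@@H](C)[C@H](C)COC(=O)N(C(C)C)C(C)C)ccc1O[Si](C(C)C)(C(C)C)C(C)C
F4 | step 6 | (1S,2S,3R)-1-lithio-4-[3-methoxy-4-(TIPS-oxy)phenyl]-2,3-dimethylbutyl N,N-di(propan-2-yl)carbamate | COc1cc(C[C@@H](C)[C@H](C)[C@H]([Li])OC(=O)N(C(C)C)C(C)C)ccc1O[Si](C(C)C)(C(C)C)C(C)C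
F5 | step 6 | lithium {(1S,2S,3R)-1-(Cb-oxy)-4-[3-methoxy-4-(TIPS-oxy)phenyl]-2,3-dimethylbutyl}(3,4-dimethoxyphenyl)(pinacolato)borate | [Li+].COc1cc(C[C@@H](C)[C@H](C)[C@@H](OC(=O)N(C(C)C)C(C)C)[B-]2(c3ccc(OC)c(OC)c3)OC(C)(C)C(C)(C)O2)ccc1O[Si](C(C)C)(C(C)C)C(C)C
F6 | step 4 | 2-{(2S)-3-[3-methoxy-4-(TIPS-oxy)phenyl]-2-methylpropyl}-4,4,5,5-tetramethyl-1,3,2-dioxaborolane | COc1cc(C[C@@H](C)CB2OC(C)(C)C(C)(C)O2)ccc1O[Si](C(C)C)(C(C)C)C(C)C
F7 | step 4 | (2R)-3-[3-methoxy-4-(TIPS-oxy)phenyl]-2-methylpropan-1-ol | COc1cc(C[C@@H](C)CO)ccc1O[Si](C(C)C)(C(C)C)C(C)C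
F8 | step 4 | (2R)-3-[3-methoxy-4-(TIPS-oxy)phenyl]-2-methylpropyl N,N-di(propan-2-yl)carbamate | COc1cc(C[C@@H](C)COC(=O)N(C(C)C)C(C)C)ccc1O[Si](C(C)C)(C(C)C)C(C)C
F9 | step 4 | (1S,2R)-1-lithio-3-[3-methoxy-4-(TIPS-oxy)phenyl]-2-methylpropyl N,N-di(propan-2-yl)carbamate | COc1cc(C[C@@H](C)[C@H]([Li])OC(=O)N(C(C)C)C(C)C)ccc1O[Si](C(C)C)(C(C)C)C(C)C
F10 | step 4 | lithium {(1S,2R)-1-(Cb-oxy)-3-[3-methoxy-4-(TIPS-oxy)phenyl]-2-methylpropyl}(methyl)(pinacolato)borate | [Li+].COc1cc(C[C@@H](C)[C@@H](OC(=O)N(C(C)C)C(C)C)[B-]2(C)OC(C)(C)C(C)(C)O2)ccc1O[Si](C(C)C)(C(C)C)C(C)C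
F11 | step 8 | (1R,2S,3R)-1-(3,4-dimethoxyphenyl)-4-(4-hydroxy-3-methoxyphenyl)-2,3-dimethylbutan-1-ol | COc1cc(C[C@@H](C)[C@H](C)[C@@H](O)c2ccc(OC)c(OC)c2)ccc1O
F12 | step 8 | (1R,2S,3R)-4-(4-acetoxy-3-methoxyphenyl)-1-(3,4-dimethoxyphenyl)-2,3-dimethylbutyl acetate | COc1cc(C[C@@H](C)[C@H](C)[C@@H](OC(C)=O)c2ccc(OC)c(OC)c2)ccc1OC(C)=O
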